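**Retrosynthetic overview**

1. Numbering: bicyclo[3.3.1]nonane with C1 and C5 as bridgeheads (C1 beside C8), C2 and C4 the carbonyl carbons flanking aroyl-bearing C3, C6 CH2, C7 the prenyl CH, C8 the methyl/homoprenyl carbon, C9 the bridging ketone; ring A = C1–C5 with C9, ring B = C5–C8 with C9 and C1. End game: the phenol comes from its triisopropylsilyl ether, the prenyls on C1, C5 and C7 from allyl groups in one threefold cross-metathesis, and the C7 allyl from a C7 iodide by radical allylation.
2. Key disconnection C1–C8 (with C7–I): iodonium-triggered cation–olefin closure of ring B. The strategy rests on the E-geranyl chain C6–C7=C8 attached to C5 of a dearomatised acylphloroglucinol (ring A), whose C7=C8 olefin can fold over ring A to reach the enol carbon C1 across C9.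
3. C1 and C5 carry allyl, not prenyl, during this closure. A prenyl on C5 would offer C1 the same trisubstituted olefin at the same distance as the geranyl chain; allyl stays out of the iodine chemistry and becomes prenyl in the metathesis that C7 needs anyway.
4. The precursor comes from enantioselective dearomative C-geranylation of a Cs-symmetric 3,5-diallyl aroylphloroglucinol (sets C5). That compound comes from phloroglucinol by Houben–Hoesch aroylation, palladium-catalysed C-diallylation and silylation of the one unhindered phenol.
5. Ring order: ring A is the phloroglucinol ring, dearomatised in step 4; ring B is closed in step 5.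

Key step: step 5

Remark: every β-dicarbonyl compound below is a mixture of enol tautomers; one tautomer is drawn, and the descriptors refer to that tautomer.

**Route**

Step 1
Reactants: 1 phloroglucinol; 2 3-hydroxybenzonitrile
Product: 4 (3-hydroxyphenyl)(2,4,6-trihydroxyphenyl)methanone, via ketiminium chloride 3 (not isolated)
Conditions: ZnCl2, HCl (g), Et2O, 0 °C to rt; then H2O, 100 °C
Reagents that add atoms: water, O
Why: Houben–Hoesch acylation: the nitrile activated by HCl and ZnCl2 is attacked once by the very electron-rich phloroglucinol ring, the ketiminium salt 3 deactivates the ring against a second acylation, and its hydrolysis should give the ketone without protection of the 3'-hydroxyl.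

Step 2
Reactants: 4 (3-hydroxyphenyl)(2,4,6-trihydroxyphenyl)methanone; 5 allyl methyl carbonate
Product: 6 (3,5-diallyl-2,4,6-trihydroxyphenyl)(3-hydroxyphenyl)methanone
Conditions: 5 (2.1 equiv), Pd(PPh3)4 (5 mol %), THF, 0 °C to rt
Reagents that add atoms: none
Why: Tsuji–Trost allylation: ionisation of 5 by zerovalent palladium gives a π-allyl palladium complex and methoxide, the phloroglucinolate so formed is allylated at its two free ring carbons (C-allylation is irreversible, whereas any allyl aryl ether formed at the 3'-hydroxyl re-ionises under the catalyst), and two equivalents of 5 should stop the reaction at the aromatic diallyl stage.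

Step 3
Reactants: 6 (3,5-diallyl-2,4,6-trihydroxyphenyl)(3-hydroxyphenyl)methanone
Product: 7 (3,5-diallyl-2,4,6-trihydroxyphenyl)[3-(triisopropylsilyloxy)phenyl]methanone
Conditions: TIPSCl (1.05 equiv), imidazole, DMF, 0 °C
Reagents that add atoms: triisopropylsilyl chloride, CC(C)[Si](Cl)(C(C)C)C(C)C
Why: Selective O-silylation on steric grounds: the 3'-hydroxyl is the only phenol of 6 that is neither flanked by two ortho substituents nor hydrogen-bonded to the ketone, so one equivalent of the bulky silyl chloride should react there, and the triisopropylsilyl ether is chosen because it withstands the hydroxide base of step 4.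

Step 4
Reactants: 7 (3,5-diallyl-2,4,6-trihydroxyphenyl)[3-(triisopropylsilyloxy)phenyl]methanone; 8 geranyl bromide
Product: 9 (6R)-4,6-diallyl-6-[(2E)-3,7-dimethylocta-2,6-dienyl]-3,5-dihydroxy-2-[3-(triisopropylsilyloxy)benzoyl]cyclohexa-2,4-dien-1-one (the dearomatised precursor; its C6 is C5 of the target numbering, R)
Conditions: 8 (1.2 equiv), N-(9-anthracenylmethyl)-O-allylcinchoninium or -cinchonidinium bromide (10 mol %, pseudoenantiomer giving the (6R) product), CsOH·H2O, toluene, −40 °C
Reagents that add atoms: none
Why: Proposed new method: alkylative dearomatisation (SN2 C-alkylation of the phloroglucinolate at an alkyl-bearing ring carbon) is established for 3,5-dialkyl acylphloroglucinols, and the enantioselective version proposed here rests on the Cs symmetry of 7, whose two allyl-bearing carbons each have enantiotopic faces, so that the phenoxide held in a tight ion pair by the chiral quaternary ammonium cation in a non-polar medium should present only one of these faces to the primary allylic bromide and set C5 as R with the E olefin intact; the closest known reaction types are the cinchona phase-transfer-catalysed enantioselective alkylative dearomatisation–annulation of 3,5-diprenyl benzoylphloroglucinols with Michael-type electrophiles and the asymmetric phase-transfer allylation of enolates, and the catalyst pseudoenantiomer (cinchonine or cinchonidine series) is to be chosen for the R sense.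

Step 5
Reactants: 9 the dearomatised precursor
Product: 10 (1S,5S,7R,8R)-1,5-diallyl-4-hydroxy-7-iodo-8-methyl-8-(4-methylpent-3-enyl)-3-[3-(triisopropylsilyloxy)benzoyl]bicyclo[3.3.1]non-3-ene-2,9-dione
Conditions: I2 (3 equiv), KI, KHCO3, THF/H2O, 0 °C to rt, dark
Reagents that add atoms: iodine, II
Why: Bicarbonate ionises the vinylogous acid O9–C9=C1–C2=O of 9, iodine reversibly forms an iodonium ion on the electron-rich C7=C8 olefin of the geranyl chain, and the enolate carbon C1 opens it at the tertiary (Markovnikov) carbon C8 anti to iodine, forming C1–C8 and C7–I; the closest known reaction type is the iodonium-induced carbocyclisation (I2, KI, KHCO3) of dearomatised C5-allyl phloroglucinol vinylogous acids, and bond formation between a substituted C1 and a tertiary C8 is known from acid-mediated cation cyclisations in this compound class. Ring B (C1–C8–C7–C6–C5–C9) closes 6-endo-trig with respect to the olefin through a chair in which the chain reaches C1 across C9. C1 is set by the tether, because the geranyl arm can reach only the ring face from which it projects at the existing C5 centre; C7 and C8 are tied to each other by anti addition across the E olefin (methyl and iodine cis on ring B) and to C5 by the chair, which places the C8 methyl axial and the homoprenyl chain and the C7 iodide equatorial (exo). The step needs alkylation at C1 and not at C3 or an enol oxygen: C1 is the alkyl-substituted central carbon of the ionised 1,3-dicarbonyl unit, C3 is the hindered hydrogen-bonded triketone carbon, and the soft iodonium in the chair array should favour carbon over oxygen. It also needs reaction at the C7=C8 olefin only, which the substrate secures because the spectators on C1 and C5 are monosubstituted allyl groups that react with iodine far more slowly than a trisubstituted olefin, and because the remote C=CMe2 olefin has no nucleophile within five- or six-membered reach, so that its iodonium formation, like iodination at C1, is reversible in the presence of iodide.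

Step 6
Reactants: 10 the C7 iodide; 11 allyltributylstannane
Product: 12 (1S,5S,7R,8S)-1,5,7-triallyl-4-hydroxy-8-methyl-8-(4-methylpent-3-enyl)-3-[3-(triisopropylsilyloxy)benzoyl]bicyclo[3.3.1]non-3-ene-2,9-dione
Conditions: 11 (10 equiv), AIBN (cat.), PhH (1 M in 10), 80 °C
Reagents that add atoms: none
Why: Keck radical allylation: tributylstannyl radical abstracts the C7 iodine, the planar secondary C7 radical adds to the stannane on its exo face (the endo face lies under ring A and its aroyl group) and expels the tin radical, so allyl should take the equatorial position of the iodide; closure onto the C1 or C5 allyl groups is barred because both are equatorial on the rigid bicycle, 5-exo closure onto the homoprenyl olefin on C8 would need a trans-fused transition state on the exo face or an approach under ring A and is countered by the high stannane concentration, and the excess of 11 also covers any protodestannylation by the acidic enol.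

Step 7
Reactants: 12 the triallyl compound; 13 2-methyl-2-butene
Product: 14 (1S,5S,7R,8S)-4-hydroxy-8-methyl-1,5,7-tris(3-methylbut-2-enyl)-8-(4-methylpent-3-enyl)-3-[3-(triisopropylsilyloxy)benzoyl]bicyclo[3.3.1]non-3-ene-2,9-dione
Conditions: 13 (60 equiv), second-generation Grubbs catalyst (15 mol %), CH2Cl2, 40 °C, sealed tube
Reagents that add atoms: none
Why: Olefin cross-metathesis: each of the three monosubstituted allyl groups (C1, C5, C7) takes one isopropylidene unit from one molecule of 13 and gives up its CH2 terminus as propene, so three equivalents of 13 are consumed, and the large excess should drive all three exchanges to completion and outrun ring-closing between neighbouring side chains, while the trisubstituted homoprenyl olefin and the stereocentres are not touched.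

Step 8
Reactants: 14 the triprenyl silyl ether
Product: 15 (1S,5S,7R,8S)-4-hydroxy-3-(3-hydroxybenzoyl)-8-methyl-1,5,7-tris(3-methylbut-2-enyl)-8-(4-methylpent-3-enyl)bicyclo[3.3.1]non-3-ene-2,9-dione (CNP0406274.2)
Conditions: Bu4NF, AcOH, THF, 0 °C
Reagents that add atoms: none
Why: Fluoride-mediated cleavage of the aryl silyl ether, driven by Si–F bond formation, should free the phenol, and the acetic acid buffer keeps the medium from turning basic so that the enolised triketone, the four trisubstituted olefins and the stereocentres stay as they are.

**Compound list**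

1 | phloroglucinol (benzene-1,3,5-triol) | Oc1cc(O)cc(O)c1 | starting material
2 | 3-hydroxybenzonitrile | N#Cc1cccc(O)c1 | starting material
3 | (3-hydroxyphenyl)(2,4,6-trihydroxyphenyl)methaniminium chloride | [NH2+]=C(c1cccc(O)c1)c1c(O)cc(O)cc1O.[Cl-] | intermediate
4 | (3-hydroxyphenyl)(2,4,6-trihydroxyphenyl)methanone | O=C(c1cccc(O)c1)c1c(O)cc(O)cc1O | intermediate
5 | allyl methyl carbonate | C=CCOC(=O)OC | starting material
6 | (3,5-diallyl-2,4,6-trihydroxyphenyl)(3-hydroxyphenyl)methanone | C=CCc1c(O)c(CC=C)c(O)c(C(=O)c2cccc(O)c2)c1O | intermediate
7 | (3,5-diallyl-2,4,6-trihydroxyphenyl)[3-(triisopropylsilyloxy)phenyl]methanone | C=CCc1c(O)c(CC=C)c(O)c(C(=O)c2cccc(O[Si](C(C)C)(C(C)C)C(C)C)c2)c1O | intermediate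
8 | geranyl bromide, (E)-1-bromo-3,7-dimethylocta-2,6-diene | CC(C)=CCC/C(C)=C/CBr | starting material
9 | (6R)-4,6-diallyl-6-[(2E)-3,7-dimethylocta-2,6-dienyl]-3,5-dihydroxy-2-[3-(triisopropylsilyloxy)benzoyl]cyclohexa-2,4-dien-1-one; quaternary carbon (C5 of the target numbering) R, bearing allyl and E-geranyl | CC(C)=CCC/C(C)=C/C[C@]2(CC=C)C(O)=C(CC=C)C(=O)C(C(=O)c1cccc(O[Si](C(C)C)(C(C)C)C(C)C)c1)=C2O | intermediate
10 | (1S,5S,7R,8R)-1,5-diallyl-4-hydroxy-7-iodo-8-methyl-8-(4-methylpent-3-enyl)-3-[3-(triisopropylsilyloxy)benzoyl]bicyclo[3.3.1]non-3-ene-2,9-dione; iodide exo (equatorial), C8 methyl axial | CC(C)=CCC[C@@]1(C)[C@H](I)C[C@]2(CC=C)C(=O)[C@@]1(CC=C)C(=O)C(C(=O)c1cccc(O[Si](C(C)C)(C(C)C)C(C)C)c1)=C2O | intermediate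
11 | allyltributylstannane | C=CC[Sn](CCCC)(CCCC)CCCC | starting material
12 | (1S,5S,7R,8S)-1,5,7-triallyl-4-hydroxy-8-methyl-8-(4-methylpent-3-enyl)-3-[3-(triisopropylsilyloxy)benzoyl]bicyclo[3.3.1]non-3-ene-2,9-dione; C7 allyl exo | CC(C)=CCC[C@@]1(C)[C@H](CC=C)C[C@]2(CC=C)C(=O)[C@@]1(CC=C)C(=O)C(C(=O)c1cccc(O[Si](C(C)C)(C(C)C)C(C)C)c1)=C2O | intermediate
13 | 2-methyl-2-butene | CC=C(C)C | starting material
14 | (1S,5S,7R,8S)-4-hydroxy-8-methyl-1,5,7-tris(3-methylbut-2-enyl)-8-(4-methylpent-3-enyl)-3-[3-(triisopropylsilyloxy)benzoyl]bicyclo[3.3.1]non-3-ene-2,9-dione | CC(C)=CCC[C@@]1(C)[C@H](CC=C(C)C)C[C@]2(CC=C(C)C)C(=O)[C@@]1(CC=C(C)C)C(=O)C(C(=O)c1cccc(O[Si](C(C)C)(C(C)C)C(C)C)c1)=C2O | intermediate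
15 | (1S,5S,7R,8S)-4-hydroxy-3-(3-hydroxybenzoyl)-8-methyl-1,5,7-tris(3-methylbut-2-enyl)-8-(4-methylpent-3-enyl)bicyclo[3.3.1]non-3-ene-2,9-dione (CNP0406274.2) | CC(C)=CCC[C@@]1(C)[C@H](CC=C(C)C)C[C@]2(CC=C(C)C)C(=O)[C@@]1(CC=C(C)C)C(=O)C(C(=O)c1cccc(O)c1)=C2O | target

**Step count**

Total steps: 8. Longest linear sequence: 8 steps (1 to 15).

**Steps most likely to fail**

Step 4 (proposed new method). The chiral ion pair may not tell the two enantiotopic faces of the allyl-bearing ring carbons apart well enough, and O-geranylation may compete with C-alkylation. The fallback sets out from 7 and uses known chemistry. Alkylative dearomatisation with 8 and LiN(SiMe3)2 in THF at 0 °C, without chiral control, should give the racemic dearomatised geranyl compound F1. This is resolved by preparative chromatography on an amylose tris(3,5-dimethylphenylcarbamate) chiral stationary phase. The R enantiomer is 9, where the route is rejoined before step 5.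

Step 5. Ring closure through an enol oxygen (iodoetherification at C8 by O9 or O4) may outrun C1–C8 bond formation, iodide may reverse the closure, and a boat-type closure would erode the relationship of C7/C8 to C5. The fallback sets out from 9 and changes the trigger and the form of the nucleophile. N-(Phenylseleno)phthalimide with SnCl4 in CH2Cl2 at −78 °C acts on the neutral enol. The seleniranium ion on C7=C8 should be opened by C1 at C8 in the same anti sense to give the C7 phenylselenide F2. Radical allylation of its C–Se bond with 11 and AIBN in PhH at 80 °C, as in step 6, should then give 12, where the route is rejoined before step 7.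

Step 6. The C7 radical and the homoprenyl olefin on C8 form a 5-hexenyl radical, so 5-exo ring closure may outrun the bimolecular allyl transfer; reduction of the radical and attack from the endo face are lesser risks. The fallback sets out from 10 and takes the olefin out of reach before the radical is formed. Dimethyldioxirane (1 equiv) in acetone/CH2Cl2 at −40 °C should epoxidise only the trisubstituted homoprenyl olefin, since the allyl groups are monosubstituted and the enol is electron-poor, and give the epoxy iodide F3 as a mixture of two epimers at the oxirane carbon. Radical allylation with 11 and AIBN in PhH at 80 °C should then give the triallyl epoxide F4. Deoxygenation with Zn, NaI and NaOAc in AcOH at rt (iodohydrin formation, then reductive elimination) should restore the olefin and give 12, where the route is rejoined before step 7.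

**Further compounds**

F1 | step 4 | racemic 4,6-diallyl-6-[(2E)-3,7-dimethylocta-2,6-dienyl]-3,5-dihydroxy-2-[3-(triisopropylsilyloxy)benzoyl]cyclohexa-2,4-dien-1-one | CC(C)=CCC/C(C)=C/CC2(CC=C)C(O)=C(CC=C)C(=O)C(C(=O)c1cccc(O[Si](C(C)C)(C(C)C)C(C)C)c1)=C2O
F2 | step 5 | (1S,5S,7R,8R)-1,5-diallyl-4-hydroxy-8-methyl-8-(4-methylpent-3-enyl)-7-(phenylselanyl)-3-[3-(triisopropylsilyloxy)benzoyl]bicyclo[3.3.1]non-3-ene-2,9-dione | CC(C)=CCC[C@@]1(C)[C@H]([Se]c3ccccc3)C[C@]2(CC=C)C(=O)[C@@]1(CC=C)C(=O)C(C(=O)c1cccc(O[Si](C(C)C)(C(C)C)C(C)C)c1)=C2O
F3 | step 6 | (1S,5S,7R,8R)-1,5-diallyl-8-[2-(3,3-dimethyloxiran-2-yl)ethyl]-4-hydroxy-7-iodo-8-methyl-3-[3-(triisopropylsilyloxy)benzoyl]bicyclo[3.3.1]non-3-ene-2,9-dione, both epimers at the oxirane carbon | CC3(C)OC3CC[C@@]1(C)[C@H](I)C[C@]2(CC=C)C(=O)[C@@]1(CC=C)C(=O)C(C(=O)c1cccc(O[Si](C(C)C)(C(C)C)C(C)C)c1)=C2O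
F4 | step 6 | (1S,5S,7R,8S)-1,5,7-triallyl-8-[2-(3,3-dimethyloxiran-2-yl)ethyl]-4-hydroxy-8-methyl-3-[3-(triisopropylsilyloxy)benzoyl]bicyclo[3.3.1]non-3-ene-2,9-dione, both epimers at the oxirane carbon | CC3(C)OC3CC[C@@]1(C)[C@H](CC=C)C[C@]2(CC=C)C(=O)[C@@]1(CC=C)C(=O)C(C(=O)c1cccc(O[Si](C(C)C)(C(C)C)C(C)C)c1)=C2O
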